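**Retrosynthetic overview**

1. Grevirobstol B is a 22-membered diaryl ether: ring A is a 5-aryloxy-3-alkylphenol (OH on C1, chain on C3, ether oxygen on C5, hydrogens on C2, C4, C6), ring B a 2,4-dihydroxy-6-alkylphenyl ether, and a (CH2)16 chain joins ring A C3 to ring B.
2. The strategy rests on that ring A pattern: cutting C1–C6, C4–C5 and C1–C2 returns C1(=O)/C2/C3/C4 to a 3-alkylcyclobutenone and C5/C6 to an ethynyl ether on the ring B oxygen.
3. A thermal vinylketene–ynol ether benzannulation, run intramolecularly, should therefore build ring A and close the macrocycle in one operation; the two ring B hydroxyls travel as methyl ethers and are freed last with BBr3.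
4. The precursor comes from 1-bromo-3,5-dimethoxybenzene (Vilsmeier, B-alkyl Suzuki with hexadeca-1,15-diene, Dakin), trichloroethylene (dichlorovinyl ether, later n-BuLi) and 3-ethoxycyclobutenone (Grignard addition).
5. Ring order: ring B is purchased; ring A and the 22-membered ring form together in the key step.

Key step: step 8

Remark: the target is achiral, so no stereocentre has to be set; the E geometry of the dichlorovinyl ether is lost at the alkyne stage and the sp3 centres of in-situ intermediates are racemic. Hexadeca-1,15-diene and 3-ethoxycyclobut-2-en-1-one are taken as purchasable.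

**Route**

Step 1
Reactants: 1 1-bromo-3,5-dimethoxybenzene
Product: 2 2-bromo-4,6-dimethoxybenzaldehyde
Conditions: POCl3, DMF, 0 to 90 °C; then ice–water
Reagents that add atoms: N,N-dimethylformamide, CN(C)C=O; water, O
Why: Vilsmeier–Haack formylation, in which the chloroiminium ion attacks the position para to one methoxy group and ortho to the other (next to bromine), which is less hindered than the site between the two methoxy groups, and hydrolysis of the iminium salt gives the aldehyde.

Step 2
Reactants: 2 2-bromo-4,6-dimethoxybenzaldehyde; 3 hexadeca-1,15-diene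
Product: 5 2-(hexadec-15-en-1-yl)-4,6-dimethoxybenzaldehyde, via alkylborane 4 (not isolated)
Conditions: 3 (4 equiv), 9-BBN (1.3 equiv), THF, 0 °C to rt; then 2, PdCl2(dppf) (5 mol %), K3PO4 (3 M aq.), DMF, 60 °C
Reagents that add atoms: none
Why: B-alkyl Suzuki–Miyaura coupling, in which 9-BBN adds anti-Markovnikov to one terminal alkene of the excess diene (the excess suppresses double hydroboration and leaves no B–H to reduce the aldehyde) and the primary alkylborane couples with the aryl bromide, whose oxidative addition is favoured by the ortho formyl group.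

Step 3
Reactants: 5 2-(hexadec-15-en-1-yl)-4,6-dimethoxybenzaldehyde
Product: 7 2-(hexadec-15-en-1-yl)-4,6-dimethoxyphenol, via aryl formate 6 (not isolated)
Conditions: 30% H2O2, H2SO4 (cat.), MeOH, rt
Reagents that add atoms: hydrogen peroxide, OO
Why: Dakin-type oxidation (acid-catalysed Baeyer–Villiger reaction with H2O2), in which the electron-rich aryl group migrates to oxygen and the formate is methanolysed in the same flask, while the isolated terminal alkene does not react with H2O2.

Step 4
Reactants: 7 2-(hexadec-15-en-1-yl)-4,6-dimethoxyphenol; 8 trichloroethylene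
Product: 10 2-{[(E)-1,2-dichloroethenyl]oxy}-1-(hexadec-15-en-1-yl)-3,5-dimethoxybenzene, via dichloroacetylene 9 (not isolated)
Conditions: 8 (1.5 equiv), K2CO3, DMF, 70 °C
Reagents that add atoms: none
Why: Known O-dichlorovinylation of phenols, in which carbonate eliminates HCl from trichloroethylene and anti addition of the phenol O–H across the resulting dichloroacetylene gives the (E)-1,2-dichlorovinyl ether, the terminal alkene being inert.

Step 5
Reactants: 10 2-{[(E)-1,2-dichloroethenyl]oxy}-1-(hexadec-15-en-1-yl)-3,5-dimethoxybenzene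
Product: 12 16-(2-{[(E)-1,2-dichloroethenyl]oxy}-3,5-dimethoxyphenyl)hexadecan-1-ol, via alkylborane 11 (not isolated)
Conditions: 9-BBN, THF, 0 °C to rt; then NaOH (3 M aq.), 30% H2O2, 0 °C to rt
Reagents that add atoms: hydrogen peroxide, OO
Why: Hydroboration–oxidation, in which the bulky 9-BBN adds only to the monosubstituted alkene (boron on the terminal carbon) and not to the chlorinated, electron-poor enol ether, and alkaline H2O2 converts the C–B bond into the primary alcohol.

Step 6
Reactants: 12 16-(2-{[(E)-1,2-dichloroethenyl]oxy}-3,5-dimethoxyphenyl)hexadecan-1-ol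
Product: 13 1-(16-bromohexadecyl)-2-{[(E)-1,2-dichloroethenyl]oxy}-3,5-dimethoxybenzene
Conditions: CBr4, PPh3, CH2Cl2, 0 °C to rt
Reagents that add atoms: carbon tetrabromide, BrC(Br)(Br)Br
Why: Appel reaction, in which bromide displaces the alkoxyphosphonium group in an SN2 step under neutral conditions that leave the dichlorovinyl and methyl ethers untouched.

Step 7
Reactants: 13 1-(16-bromohexadecyl)-2-{[(E)-1,2-dichloroethenyl]oxy}-3,5-dimethoxybenzene; 14 3-ethoxycyclobut-2-en-1-one
Product: 19 3-[16-(2-ethynyloxy-3,5-dimethoxyphenyl)hexadecyl]cyclobut-2-en-1-one, via Grignard reagent 15 (not isolated), via bromomagnesium cyclobutenolate 16 (not isolated), via lithium aryloxyacetylide 17 (not isolated), via ethoxycyclobutenol 18 (not isolated)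
Conditions: Mg, THF, 30 °C; then 14, THF, −78 °C; then n-BuLi (2.5 equiv), −78 to −40 °C; then 0.5 M HCl, Et2O, 0 °C, short contact
Reagents that add atoms: none
Why: Telescoped sequence of known reactions, in which Mg inserts into the primary C–Br bond while the vinylic C–Cl bonds are inert, the Grignard reagent adds 1,2 to the vinylogous ester 14 (Danheiser-type cyclobutenone synthesis), n-BuLi converts the dichlorovinyl ether into the lithium aryloxyacetylide by elimination and chlorine–lithium exchange while the ketone is still masked as the alkoxide, and cold dilute acid protonates the acetylide and hydrolyses the tertiary allylic enol ether to the 3-alkylcyclobutenone (Stork–Danheiser-type transposition) much faster than it hydrates the aryl ynol ether.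

Step 8
Reactants: 19 3-[16-(2-ethynyloxy-3,5-dimethoxyphenyl)hexadecyl]cyclobut-2-en-1-one
Product: 24 grevirobstol B ring B dimethyl ether (22-membered macrocyclic phenol), via vinylketene 20 (not isolated), via macrocyclic vinylcyclobutenone 21 (not isolated), via macrocyclic dienylketene 22 (not isolated), via cyclohexadienone 23 (not isolated)
Conditions: toluene, 110 °C, 19 added by syringe pump over 10 h to a final concentration of about 0.5 mM, then 4 h
Reagents that add atoms: none
Why: Proposed new method: thermal 4π (conrotatory) opening of the cyclobutenone gives vinylketene 20, the terminal carbon of the aryloxyalkyne attacks the ketene carbonyl carbon in a [2+2] cycloaddition that forms C1–C6 and C4–C5 of ring A and gives 21, 21 opens (4π) to dienylketene 22, and 6π (disrotatory) closure forms C1–C2 and gives dienone 23, which enolises to phenol 24. The closest known reaction is the intermolecular Danheiser benzannulation of 3-alkylcyclobutenones with alkoxy- and siloxyalkynes, which gives 5-alkylresorcinol monoethers of the same regiochemistry, but neither an aryloxyalkyne partner nor a ring-closing version is established. The 22-membered ring closes in the intramolecular ketene–alkyne [2+2] cycloaddition (end-to-end macrocyclisation over a flexible (CH2)16 tether that carries no ring strain), and ring A closes by 6π electrocyclisation of the dienylketene followed by tautomerisation. No stereocentre is formed in 24: the sp3 carbon of 21 is racemic and becomes sp2 in 22. The step needs the regiochemistry of the cycloaddition, which the oxygen of the ynol ether secures by making the terminal alkyne carbon the nucleophile (so that the ether oxygen ends meta to the hydroxyl with the chain meta to both), and it needs ring closure to beat bimolecular reaction, which high dilution and the reversible return of the ketene to the cyclobutenone secure. The sense of rotation in the opening of 21 is not critical, since a dienylketene of the wrong geometry can only revert to 21.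

Step 9
Reactants: 24 grevirobstol B ring B dimethyl ether
Product: 25 grevirobstol B
Conditions: BBr3 (6 equiv), CH2Cl2, −78 to 0 °C; then H2O
Reagents that add atoms: none
Why: Lewis acid-mediated demethylation, in which BBr3 coordinates each methoxy oxygen and bromide attacks the methyl group (SN2), whereas the diaryl ether has no sp3 carbon on oxygen and survives.

**Compound list**

1 | 1-bromo-3,5-dimethoxybenzene | COc1cc(Br)cc(OC)c1 | starting material
2 | 2-bromo-4,6-dimethoxybenzaldehyde | COc1cc(Br)c(C=O)c(OC)c1 | intermediate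
3 | hexadeca-1,15-diene | C=CCCCCCCCCCCCCCC=C | starting material
4 | 9-(hexadec-15-en-1-yl)-9-borabicyclo[3.3.1]nonane | C=CCCCCCCCCCCCCCCB1C2CCCC1CCC2 | intermediate
5 | 2-(hexadec-15-en-1-yl)-4,6-dimethoxybenzaldehyde | C=CCCCCCCCCCCCCCCc1cc(OC)cc(OC)c1C=O | intermediate
6 | 2-(hexadec-15-en-1-yl)-4,6-dimethoxyphenyl formate | C=CCCCCCCCCCCCCCCc1cc(OC)cc(OC)c1OC=O | intermediate
7 | 2-(hexadec-15-en-1-yl)-4,6-dimethoxyphenol | C=CCCCCCCCCCCCCCCc1cc(OC)cc(OC)c1O | intermediate
8 | trichloroethylene | ClC=C(Cl)Cl | starting material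
9 | dichloroacetylene | ClC#CCl | intermediate
10 | 2-{[(E)-1,2-dichloroethenyl]oxy}-1-(hexadec-15-en-1-yl)-3,5-dimethoxybenzene | Cl/C=C(/Cl)Oc1c(OC)cc(OC)cc1CCCCCCCCCCCCCCC=C | intermediate
11 | 9-[16-(2-{[(E)-1,2-dichloroethenyl]oxy}-3,5-dimethoxyphenyl)hexadecyl]-9-borabicyclo[3.3.1]nonane | Cl/C=C(/Cl)Oc1c(OC)cc(OC)cc1CCCCCCCCCCCCCCCCB1C2CCCC1CCC2 | intermediate
12 | 16-(2-{[(E)-1,2-dichloroethenyl]oxy}-3,5-dimethoxyphenyl)hexadecan-1-ol | Cl/C=C(/Cl)Oc1c(OC)cc(OC)cc1CCCCCCCCCCCCCCCCO | intermediate
13 | 1-(16-bromohexadecyl)-2-{[(E)-1,2-dichloroethenyl]oxy}-3,5-dimethoxybenzene | Cl/C=C(/Cl)Oc1c(OC)cc(OC)cc1CCCCCCCCCCCCCCCCBr | intermediate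
14 | 3-ethoxycyclobut-2-en-1-one | CCOC1=CC(=O)C1 | starting material
15 | [16-(2-{[(E)-1,2-dichloroethenyl]oxy}-3,5-dimethoxyphenyl)hexadecyl]magnesium bromide | Cl/C=C(/Cl)Oc1c(OC)cc(OC)cc1CCCCCCCCCCCCCCCC[Mg]Br | intermediate
16 | bromomagnesium 1-[16-(2-{[(E)-1,2-dichloroethenyl]oxy}-3,5-dimethoxyphenyl)hexadecyl]-3-ethoxycyclobut-2-en-1-olate (racemic) | Cl/C=C(/Cl)Oc1c(OC)cc(OC)cc1CCCCCCCCCCCCCCCCC1(O[Mg]Br)C=C(OCC)C1 | intermediate
17 | lithium acetylide of the ethynyl ether, bromomagnesium 3-ethoxy-1-{16-[2-(lithioethynyloxy)-3,5-dimethoxyphenyl]hexadecyl}cyclobut-2-en-1-olate (racemic) | [Li]C#COc1c(OC)cc(OC)cc1CCCCCCCCCCCCCCCCC1(O[Mg]Br)C=C(OCC)C1 | intermediate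
18 | 3-ethoxy-1-[16-(2-ethynyloxy-3,5-dimethoxyphenyl)hexadecyl]cyclobut-2-en-1-ol (racemic) | C#COc1c(OC)cc(OC)cc1CCCCCCCCCCCCCCCCC1(O)C=C(OCC)C1 | intermediate
19 | 3-[16-(2-ethynyloxy-3,5-dimethoxyphenyl)hexadecyl]cyclobut-2-en-1-one | C#COc1c(OC)cc(OC)cc1CCCCCCCCCCCCCCCCC1=CC(=O)C1 | intermediate
20 | vinylketene, 3-[16-(2-ethynyloxy-3,5-dimethoxyphenyl)hexadecyl]buta-1,3-dien-1-one | C#COc1c(OC)cc(OC)cc1CCCCCCCCCCCCCCCCC(=C)C=C=O | intermediate
21 | macrocyclic [2+2] adduct, a cyclobut-2-en-1-one whose C3 carries the ring B oxygen and whose C4 carries the 1-methylidene end of the C16 chain (22-membered ring, racemic) | O=C1C=C2Oc3c(OC)cc(OC)cc3CCCCCCCCCCCCCCCCC(=C)C12 | intermediate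
22 | macrocyclic dienylketene, (E)-3-aryloxy-5-methylidene-penta-1,3-dien-1-one unit bridged by the C16 chain to ring B | O=C=C/C1=C\C(=C)CCCCCCCCCCCCCCCCc2cc(OC)cc(OC)c2O1 | intermediate
23 | macrocyclic cyclohexa-2,4-dien-1-one (keto tautomer of 24) | O=C1C=C2C=C(CCCCCCCCCCCCCCCCc3cc(OC)cc(OC)c3O2)C1 | intermediate
24 | grevirobstol B ring B dimethyl ether | Oc1cc2cc(c1)Oc1c(OC)cc(OC)cc1CCCCCCCCCCCCCCCC2 | intermediate
25 | grevirobstol B | Oc1cc2cc(c1)Oc1c(O)cc(O)cc1CCCCCCCCCCCCCCCC2 | target

**Totals**

Total step count: 9. Longest linear sequence: 9 steps (1 to 25).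

**Steps most likely to fail**

1. Step 8. The large-ring cycloaddition may be slower than bimolecular consumption of the vinylketene (dimerisation, acylation of the product phenol, reaction with the alkyne of a second molecule). The aryloxyalkyne, less nucleophilic than an alkoxyalkyne, may also polymerise on long heating before it is trapped.
Fallback (known chemistry; ring A is brought in ready-made and the macrocycle is closed by C–C coupling): it sets out from phenol 7. Ullmann-type O-arylation of 7 with excess 3,5-dibromoanisole (CuI (copper monoiodide), picolinic acid, K3PO4, DMSO, 90 °C) should give 1-bromo-3-[2-(hexadec-15-en-1-yl)-4,6-dimethoxyphenoxy]-5-methoxybenzene F1. 9-BBN should hydroborate its terminal alkene to 9-{16-[2-(3-bromo-5-methoxyphenoxy)-3,5-dimethoxyphenyl]hexadecyl}-9-borabicyclo[3.3.1]nonane F2. Slow addition of F2 to PdCl2(dppf) and aqueous K3PO4 in DMF–THF at about 1 mM and 60 °C should close the 22-membered ring at ring A C3 by an intramolecular B-alkyl Suzuki–Miyaura coupling and give grevirobstol B trimethyl ether F3. BBr3 then cleaves all three methyl ethers, and the fallback comes back to the route at target 25.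

2. Step 7. The doubly activated tertiary cyclobutenolate may not survive the strongly basic n-BuLi stage, or the acid that unmasks the enone may also hydrate the ynol ether to an aryl acetate.
Fallback (the ynol ether never meets acid, and the ring carbonyl is an alcohol during the n-BuLi stage): it sets out from bromide 13. Alkoxide 16, made as in step 7, is hydrolysed directly with dilute HCl, without n-BuLi, to 3-[16-(2-{[(E)-1,2-dichloroethenyl]oxy}-3,5-dimethoxyphenyl)hexadecyl]cyclobut-2-en-1-one F4, in which the acid-stable dichlorovinyl ether is still in place. Luche reduction (NaBH4, CeCl3·7H2O, MeOH, −78 °C) should give 3-[16-(2-{[(E)-1,2-dichloroethenyl]oxy}-3,5-dimethoxyphenyl)hexadecyl]cyclobut-2-en-1-ol F5. n-BuLi (3.3 equiv, THF, −78 to −40 °C, then aq. NH4Cl) should give 3-[16-(2-ethynyloxy-3,5-dimethoxyphenyl)hexadecyl]cyclobut-2-en-1-ol F6. MnO2 in CH2Cl2 at rt oxidises the allylic alcohol under neutral conditions, and the fallback comes back to the route at precursor 19.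

3. Step 2. Hydride transfer from the alkylborane or its borate to the aldehyde, or protodehalogenation of the hindered aryl bromide, may compete with transmetalation.
Fallback (the chain is attached before the carbonyl group exists): it sets out from bromide 1 and borane 4. Coupling of 4 with 1 under the same PdCl2(dppf)/K3PO4 conditions should give 1-(hexadec-15-en-1-yl)-3,5-dimethoxybenzene F7. Vilsmeier–Haack formylation (POCl3, DMF, 0 to 70 °C) should then enter ortho to the chain and para to a methoxy group, as it does in 5-alkylresorcinol dimethyl ethers, and the fallback comes back to the route at aldehyde 5.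

**Further compounds**

F1 | step 8 | 1-bromo-3-[2-(hexadec-15-en-1-yl)-4,6-dimethoxyphenoxy]-5-methoxybenzene | COc1cc(Br)cc(Oc2c(OC)cc(OC)cc2CCCCCCCCCCCCCCC=C)c1
F2 | step 8 | 9-{16-[2-(3-bromo-5-methoxyphenoxy)-3,5-dimethoxyphenyl]hexadecyl}-9-borabicyclo[3.3.1]nonane | COc1cc(Br)cc(Oc2c(OC)cc(OC)cc2CCCCCCCCCCCCCCCCB2C3CCCC2CCC3)c1
F3 | step 8 | grevirobstol B trimethyl ether | COc1cc2cc(c1)Oc1c(OC)cc(OC)cc1CCCCCCCCCCCCCCCC2
F4 | step 7 | 3-[16-(2-{[(E)-1,2-dichloroethenyl]oxy}-3,5-dimethoxyphenyl)hexadecyl]cyclobut-2-en-1-one | Cl/C=C(/Cl)Oc1c(OC)cc(OC)cc1CCCCCCCCCCCCCCCCC1=CC(=O)C1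
F5 | step 7 | 3-[16-(2-{[(E)-1,2-dichloroethenyl]oxy}-3,5-dimethoxyphenyl)hexadecyl]cyclobut-2-en-1-ol (racemic) | Cl/C=C(/Cl)Oc1c(OC)cc(OC)cc1CCCCCCCCCCCCCCCCC1=CC(O)C1
F6 | step 7 | 3-[16-(2-ethynyloxy-3,5-dimethoxyphenyl)hexadecyl]cyclobut-2-en-1-ol (racemic) | C#COc1c(OC)cc(OC)cc1CCCCCCCCCCCCCCCCC1=CC(O)C1
F7 | step 2 | 1-(hexadec-15-en-1-yl)-3,5-dimethoxybenzene | C=CCCCCCCCCCCCCCCc1cc(OC)cc(OC)c1
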